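The ε-ring (carotenoid numbering C-1 to C-6) is disconnected at C-3–C-4 and C-5–C-6. Its C-4=C-5(CH3) unit is a propyne, and the remaining C-3/C-2/C-1/C-6 unit is a cyclobutanone carved from (−)-α-pinene, which supplies the gem-dimethyl C-1 and the C-2 stereocentre. A nickel-catalysed alkyne insertion cleaves the C-6–C-3 bond of the four-membered ketone and forms both ring bonds in one operation; the precursor is a 2,2-dimethyl-3-alkylcyclobutanone plus 1-(trimethylsilyl)propyne. The C-6 carbonyl then carries the polyene: C-6 is set by hydroboration, C-2′ comes from (R)-lavandulol, and two Wittig reactions on the C10 dialdehyde close the C50 chain.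

Key step: step 6

Assumption: (1S,5S)-(−)-α-pinene and natural (R)-(−)-lavandulol are bought in high enantiomeric purity and are the only sources of chirality; locants C-1 to C-6 and primed locants follow carotenoid numbering.

Step 1
Reactants: 1 (1S,5S)-(−)-α-pinene
Product: 3 cis-pinonaldehyde (2-[(1R,3R)-3-acetyl-2,2-dimethylcyclobutyl]acetaldehyde), via secondary ozonide 2 (not isolated)
Conditions: O3, CH2Cl2, −78 °C; then Me2S, −78 °C to rt
Reagents that add atoms: ozone, [O-][O+]=O
Why: Ozonolysis with reductive work-up cleaves the only C=C bond of 1 and leaves the cis-1,3-disubstituted cyclobutane with both stereocentres untouched.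

Step 2
Reactants: 3 cis-pinonaldehyde
Product: 4 keto enoate (methyl (2E)-4-[(1S,3R)-3-acetyl-2,2-dimethylcyclobutyl]-2-methylbut-2-enoate)
Conditions: methyl 2-(triphenylphosphoranylidene)propanoate (1.1 equiv), CH2Cl2, rt
Reagents that add atoms: methyl 2-(triphenylphosphoranylidene)propanoate, COC(=O)C(C)=P(c1ccccc1)(c1ccccc1)c1ccccc1
Why: Wittig reaction of a stabilised ylide, which should olefinate the aldehyde but not the methyl ketone and give the (E)-2-methyl-2-enoate.

Step 3
Reactants: 4 keto enoate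
Product: 5 cyclobutyl acetate (methyl (2E)-4-[(1S,3R)-3-(acetyloxy)-2,2-dimethylcyclobutyl]-2-methylbut-2-enoate)
Conditions: m-CPBA (2 equiv), NaHCO3, CH2Cl2, rt
Reagents that add atoms: m-chloroperoxybenzoic acid, OOC(=O)c1cccc(Cl)c1
Why: Baeyer–Villiger oxidation in which the secondary cyclobutyl carbon migrates in preference to methyl with retention of configuration, while the electron-poor enoate should not be epoxidised.

Step 4
Reactants: 5 cyclobutyl acetate
Product: 6 cyclobutanol (methyl (2E)-4-[(1S,3R)-3-hydroxy-2,2-dimethylcyclobutyl]-2-methylbut-2-enoate)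
Conditions: K2CO3 (0.2 equiv), MeOH, 0 °C to rt
Reagents that add atoms: none
Why: Base-catalysed transesterification removes the acetate, and exchange at the methyl ester is degenerate in methanol.

Step 5
Reactants: 6 cyclobutanol
Product: 7 cyclobutanone (methyl (2E)-4-[(1S)-2,2-dimethyl-3-oxocyclobutyl]-2-methylbut-2-enoate)
Conditions: Dess–Martin periodinane, NaHCO3, CH2Cl2, rt
Reagents that add atoms: none
Why: Dess–Martin oxidation of the secondary alcohol under neutral conditions; the stereocentre is β to the new carbonyl and cannot epimerise.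

Step 6
Reactants: 7 cyclobutanone; 8 1-(trimethylsilyl)propyne
Product: 9 silyl cyclohexenone (methyl (2E)-2-methyl-4-[(1S)-4,6,6-trimethyl-5-oxo-3-(trimethylsilyl)cyclohex-3-en-1-yl]but-2-enoate)
Conditions: Ni(cod)2 (10 mol %), PCy3 (20 mol %), 8 (3 equiv), toluene, 100 °C, sealed tube
Reagents that add atoms: none
Why: Zerovalent nickel couples the C=O group of 7 and the alkyne oxidatively to a spiro oxanickelacyclopentene (forming C-5–C-6); β-carbon elimination then opens the strained four-membered ring at its C(acyl)–CH2 bond (C-6–C-3), and C(sp2)–C(sp3) reductive elimination from the seven-membered nickelacycle forms C-3–C-4 and releases the enone and the catalyst. The closest known reaction type is the nickel-catalysed intermolecular insertion of internal alkynes into cyclobutanones, a formal [4+2] ring expansion by C–C activation. The six-membered ring is therefore closed by two-atom ring expansion of the cyclobutanone, its last bond by reductive elimination at nickel. No stereocentre is formed: C-2 is β to the carbonyl, takes no part in the bond reorganisation and is carried over from pinene unchanged. Two selectivities are needed: cleavage on the CH2 side and not the quaternary side, which the gem-dimethyl carbon should secure because only the unhindered primary carbon migrates to nickel, and bonding of the methyl-bearing alkyne carbon to the carbonyl carbon, which the SiMe3 group should secure because silicon stays on the nickel-bound carbon in the oxidative cyclisation and the small methyl group faces the crowded spiro centre. The trisubstituted enoate is a poor partner for nickel and should not compete with the alkyne.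

Step 7
Reactants: 9 silyl cyclohexenone
Product: 10 silyl diene (methyl (2E)-2-methyl-4-[(1S)-4,6,6-trimethyl-5-methylidene-3-(trimethylsilyl)cyclohex-3-en-1-yl]but-2-enoate)
Conditions: Zn, CH2Br2, TiCl4, THF/CH2Cl2, 0 °C to rt
Reagents that add atoms: dibromomethane, BrCBr
Why: Takai–Lombardo methylenation, a non-basic carbonyl olefination that tolerates the ester and suits hindered, enolisable ketones.

Step 8
Reactants: 10 silyl diene
Product: 12 silyl alcohol (methyl (2E)-4-[(1S,5S)-5-(hydroxymethyl)-4,6,6-trimethyl-3-(trimethylsilyl)cyclohex-3-en-1-yl]-2-methylbut-2-enoate), via B-alkyl-9-BBN adduct 11 (not isolated)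
Conditions: 9-BBN, THF, 0 to 40 °C; then 30 % H2O2, aq. NaOAc, 0 °C to rt
Reagents that add atoms: hydrogen peroxide, OO
Why: Hydroboration–oxidation in which 9-BBN places boron on the terminal carbon of the only 1,1-disubstituted alkene and delivers hydrogen to C-6 anti to the pseudoaxial C-1 methyl group, which lies on the face of the pseudoequatorial C-2 side chain, so that the new C-6 stereocentre should carry its CH2OH cis to that side chain (substrate control).

Step 9
Reactants: 12 silyl alcohol
Product: 13 ring alcohol (methyl (2E)-4-[(1R,5R)-5-(hydroxymethyl)-4,6,6-trimethylcyclohex-3-en-1-yl]-2-methylbut-2-enoate)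
Conditions: HI (57 % aq., 0.2 equiv), toluene, rt
Reagents that add atoms: none
Why: Protodesilylation of a vinylsilane, in which ipso protonation at C-4 gives a tertiary β-silyl cation at C-5 and loss of silicon returns the C-4=C-5 double bond in place (the descriptors change only because silicon leaves the priority sequence).

Step 10
Reactants: 13 ring alcohol
Product: 14 ring aldehyde (methyl (2E)-4-[(1R,5R)-5-formyl-4,6,6-trimethylcyclohex-3-en-1-yl]-2-methylbut-2-enoate)
Conditions: Dess–Martin periodinane, NaHCO3, CH2Cl2, 0 °C; used without purification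
Reagents that add atoms: none
Why: Buffered Dess–Martin oxidation should give the β,γ-unsaturated aldehyde without the enolisation that would epimerise C-6 or move the ring double bond.

Step 11
Reactants: 14 ring aldehyde
Product: 15 ring enone (methyl (2E)-2-methyl-4-[(1R,5R)-4,6,6-trimethyl-5-[(1E)-3-oxobut-1-en-1-yl]cyclohex-3-en-1-yl]but-2-enoate)
Conditions: 1-(triphenylphosphoranylidene)propan-2-one, toluene, 90 °C
Reagents that add atoms: 1-(triphenylphosphoranylidene)propan-2-one, CC(=O)C=P(c1ccccc1)(c1ccccc1)c1ccccc1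
Why: Wittig reaction with a stabilised, weakly basic ylide should give the (E)-enone and leave the α-stereocentre of the aldehyde intact.

Step 12
Reactants: 15 ring enone
Product: 16 ring vinyl carbinol (methyl (2E)-4-[(1R,5R)-5-[(1E)-3-hydroxy-3-methylpenta-1,4-dien-1-yl]-4,6,6-trimethylcyclohex-3-en-1-yl]-2-methylbut-2-enoate, both carbinol epimers)
Conditions: CH2=CHMgBr (1.2 equiv), THF, −78 °C; aq. NH4Cl
Reagents that add atoms: vinylmagnesium bromide, C=C[Mg]Br
Why: Grignard 1,2-addition to the enone should be faster at −78 °C than attack on the hindered conjugated ester; the carbinol centre forms without control and is removed in step 13.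

Step 13
Reactants: 16 ring vinyl carbinol
Product: 17 ring-end phosphonium bromide ([(2E,4E)-5-[(1R,5R)-5-[(2E)-4-methoxy-3-methyl-4-oxobut-2-en-1-yl]-2,6,6-trimethylcyclohex-2-en-1-yl]-3-methylpenta-2,4-dien-1-yl]triphenylphosphonium bromide)
Conditions: PPh3·HBr, MeOH, rt
Reagents that add atoms: triphenylphosphine hydrobromide, [Br-].c1ccc(cc1)[PH+](c1ccccc1)c1ccccc1
Why: Acid-induced ionisation of the tertiary allylic alcohol to a pentadienyl cation and capture by PPh3 at the primary terminus (allylic transposition, the classical Wittig-salt formation from vinyl carbinols), which should give mainly the (2E,4E) salt.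

Step 14
Reactants: 18 (R)-(−)-lavandulol
Product: 19 diol ((2S)-3-methyl-2-(3-methylbut-2-en-1-yl)butane-1,3-diol)
Conditions: Co(acac)2 (20 mol %), PhSiH3, O2 (1 atm), THF, rt
Reagents that add atoms: dioxygen, O=O
Why: Mukaiyama hydration (metal-hydride hydrogen atom transfer, then trapping of the tertiary radical by O2) should hydrate the less hindered 1,1-disubstituted alkene in the Markovnikov sense without touching the stereocentre or the prenyl group.

Step 15
Reactants: 19 diol
Product: 20 hydroxy aldehyde ((2R)-3-hydroxy-3-methyl-2-(3-methylbut-2-en-1-yl)butanal)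
Conditions: TEMPO (10 mol %), PhI(OAc)2, CH2Cl2, rt; used without purification
Reagents that add atoms: none
Why: TEMPO/PhI(OAc)2 oxidation is selective for the primary alcohol and neutral, so that the β-hydroxy aldehyde should neither epimerise nor undergo retro-aldol cleavage.

Step 16
Reactants: 20 hydroxy aldehyde
Product: 21 acyclic enone ((3E,5S)-6-hydroxy-6-methyl-5-(3-methylbut-2-en-1-yl)hept-3-en-2-one)
Conditions: 1-(triphenylphosphoranylidene)propan-2-one, CH2Cl2, 40 °C
Reagents that add atoms: 1-(triphenylphosphoranylidene)propan-2-one, CC(=O)C=P(c1ccccc1)(c1ccccc1)c1ccccc1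
Why: Wittig reaction with a stabilised ylide under neutral conditions, E-selective and compatible with the free tertiary alcohol and the α-stereocentre.

Step 17
Reactants: 21 acyclic enone
Product: 22 acyclic vinyl carbinol ((4E,6S)-3,7-dimethyl-6-(3-methylbut-2-en-1-yl)octa-1,4-diene-3,7-diol, both C-3 epimers)
Conditions: CH2=CHMgBr (2.5 equiv), THF, −78 to 0 °C; aq. NH4Cl
Reagents that add atoms: vinylmagnesium bromide, C=C[Mg]Br
Why: Grignard 1,2-addition to the enone after the first equivalent has deprotonated the tertiary alcohol; the new carbinol centre is uncontrolled and is removed in step 18.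

Step 18
Reactants: 22 acyclic vinyl carbinol
Product: 23 short acyclic phosphonium bromide ([(2E,4E,6S)-7-hydroxy-3,7-dimethyl-6-(3-methylbut-2-en-1-yl)octa-2,4-dien-1-yl]triphenylphosphonium bromide)
Conditions: PPh3·HBr, MeOH, rt
Reagents that add atoms: triphenylphosphine hydrobromide, [Br-].c1ccc(cc1)[PH+](c1ccccc1)c1ccccc1
Why: Allylic transposition to the phosphonium salt as in step 13; only the allylic tertiary alcohol ionises, and the non-allylic C-1′ alcohol should stay.

Step 19
Reactants: 23 short acyclic phosphonium bromide; 24 (2E)-4-acetoxy-2-methylbut-2-enal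
Product: 26 tetraenyl acetate ((2E,4E,6E,8E,10S)-11-hydroxy-3,7,11-trimethyl-10-(3-methylbut-2-en-1-yl)dodeca-2,4,6,8-tetraen-1-yl acetate), via phosphorus ylide 25 (not isolated)
Conditions: 1,2-epoxybutane (solvent and HBr acceptor), 60 °C
Reagents that add atoms: none
Why: Wittig reaction under neutral conditions, which tolerates the acetate and the free hydroxyl; the new disubstituted double bond should form mainly E, and any Z isomer converges in the isomerisation of step 22.

Step 20
Reactants: 26 tetraenyl acetate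
Product: 27 long acyclic phosphonium bromide ([(2E,4E,6E,8E,10S)-11-hydroxy-3,7,11-trimethyl-10-(3-methylbut-2-en-1-yl)dodeca-2,4,6,8-tetraen-1-yl]triphenylphosphonium bromide)
Conditions: PPh3·HBr, MeOH, rt
Reagents that add atoms: triphenylphosphine hydrobromide, [Br-].c1ccc(cc1)[PH+](c1ccccc1)c1ccccc1
Why: Ionisation of the allylic polyenyl acetate and capture of the cation by PPh3 at the primary terminus, the standard conversion of polyenyl acetates into Wittig salts.

Step 21
Reactants: 17 ring-end phosphonium bromide; 28 (2E,4E,6E)-2,7-dimethylocta-2,4,6-trienedial (C10 dialdehyde)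
Product: 30 C30 apo-aldehyde ester (methyl (2E)-2-methyl-4-[(1R,5R)-4,6,6-trimethyl-5-[(1E,3E,5E,7E,9E,11E)-3,7,12-trimethyl-13-oxotrideca-1,3,5,7,9,11-hexaen-1-yl]cyclohex-3-en-1-yl]but-2-enoate), via phosphorus ylide 29 (not isolated)
Conditions: NaOMe, MeOH/CH2Cl2, 0 °C to rt; 28 in excess (3 equiv)
Reagents that add atoms: none
Why: Wittig mono-olefination of the symmetrical dialdehyde, which is used in excess so that the second formyl group should stay free.

Step 22
Reactants: 27 long acyclic phosphonium bromide; 30 C30 apo-aldehyde ester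
Product: 32 C50 methyl ester (the target skeleton with CO2Me in place of the side-chain CH2OH; 2R,6R,2′S, all-E), via phosphorus ylide 31 (not isolated)
Conditions: NaOMe, MeOH/CH2Cl2, 0 °C to rt, dark; then n-heptane, reflux, N2
Reagents that add atoms: none
Why: Wittig reaction that closes the C50 chain, followed by thermal isomerisation that should convert Z isomers at the newly formed double bonds into the all-E polyene.

Step 23
Reactants: 32 C50 methyl ester
Product: 33 target ((2R,6R,2′S)-2-[(2E)-4-hydroxy-3-methylbut-2-en-1-yl]-2′-(3-methylbut-2-en-1-yl)-3′,4′-didehydro-1′,2′-dihydro-ε,ψ-caroten-1′-ol, all-E)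
Conditions: i-Bu2AlH (3.5 equiv), CH2Cl2, −78 °C; aq. KNaC4H4O6
Reagents that add atoms: none
Why: Hydride reduction of the only ester to the primary allylic alcohol at low temperature, which should leave the polyene, the ring alkene and the tertiary alcohol untouched.

Compound list
1 | (1S,5S)-(−)-α-pinene [(1S,5S)-2,6,6-trimethylbicyclo[3.1.1]hept-2-ene] | CC1=CC[C@H]2C[C@@H]1C2(C)C | starting material
2 | secondary ozonide of 1 (1,2,4-trioxolane across the former C=C, not isolated) | CC12OOC(O1)C[C@H]3C[C@@H]2C3(C)C | intermediate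
3 | 2-[(1R,3R)-3-acetyl-2,2-dimethylcyclobutyl]acetaldehyde (cis-pinonaldehyde) | O=CC[C@H]1C[C@@H](C(C)=O)C1(C)C | intermediate
4 | methyl (2E)-4-[(1S,3R)-3-acetyl-2,2-dimethylcyclobutyl]-2-methylbut-2-enoate | COC(=O)/C(C)=C/C[C@H]1C[C@@H](C(C)=O)C1(C)C | intermediate
5 | methyl (2E)-4-[(1S,3R)-3-(acetyloxy)-2,2-dimethylcyclobutyl]-2-methylbut-2-enoate | COC(=O)/C(C)=C/C[C@H]1C[C@@H](OC(C)=O)C1(C)C | intermediate
6 | methyl (2E)-4-[(1S,3R)-3-hydroxy-2,2-dimethylcyclobutyl]-2-methylbut-2-enoate | COC(=O)/C(C)=C/C[C@H]1C[C@@H](O)C1(C)C | intermediate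
7 | methyl (2E)-4-[(1S)-2,2-dimethyl-3-oxocyclobutyl]-2-methylbut-2-enoate | COC(=O)/C(C)=C/C[C@H]1CC(=O)C1(C)C | intermediate
8 | 1-(trimethylsilyl)propyne | CC#C[Si](C)(C)C | starting material
9 | methyl (2E)-2-methyl-4-[(1S)-4,6,6-trimethyl-5-oxo-3-(trimethylsilyl)cyclohex-3-en-1-yl]but-2-enoate | COC(=O)/C(C)=C/C[C@H]1CC([Si](C)(C)C)=C(C)C(=O)C1(C)C | intermediate
10 | methyl (2E)-2-methyl-4-[(1S)-4,6,6-trimethyl-5-methylidene-3-(trimethylsilyl)cyclohex-3-en-1-yl]but-2-enoate | COC(=O)/C(C)=C/C[C@H]1CC([Si](C)(C)C)=C(C)C(=C)C1(C)C | intermediate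
11 | B-alkyl-9-BBN adduct of 10 (boron on the exocyclic CH2, C-6 hydrogen cis to the C-2 hydrogen, not isolated) | COC(=O)/C(C)=C/C[C@H]1CC([Si](C)(C)C)=C(C)[C@@H](CB2C3CCCC2CCC3)C1(C)C | intermediate
12 | methyl (2E)-4-[(1S,5S)-5-(hydroxymethyl)-4,6,6-trimethyl-3-(trimethylsilyl)cyclohex-3-en-1-yl]-2-methylbut-2-enoate (ring substituents cis) | COC(=O)/C(C)=C/C[C@H]1CC([Si](C)(C)C)=C(C)[C@@H](CO)C1(C)C | intermediate
13 | methyl (2E)-4-[(1R,5R)-5-(hydroxymethyl)-4,6,6-trimethylcyclohex-3-en-1-yl]-2-methylbut-2-enoate | COC(=O)/C(C)=C/C[C@H]1CC=C(C)[C@@H](CO)C1(C)C | intermediate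
14 | methyl (2E)-4-[(1R,5R)-5-formyl-4,6,6-trimethylcyclohex-3-en-1-yl]-2-methylbut-2-enoate | COC(=O)/C(C)=C/C[C@H]1CC=C(C)[C@@H](C=O)C1(C)C | intermediate
15 | methyl (2E)-2-methyl-4-[(1R,5R)-4,6,6-trimethyl-5-[(1E)-3-oxobut-1-en-1-yl]cyclohex-3-en-1-yl]but-2-enoate | COC(=O)/C(C)=C/C[C@H]1CC=C(C)[C@@H](/C=C/C(C)=O)C1(C)C | intermediate
16 | methyl (2E)-4-[(1R,5R)-5-[(1E)-3-hydroxy-3-methylpenta-1,4-dien-1-yl]-4,6,6-trimethylcyclohex-3-en-1-yl]-2-methylbut-2-enoate (carbinol epimers) | COC(=O)/C(C)=C/C[C@H]1CC=C(C)[C@@H](/C=C/C(C)(O)C=C)C1(C)C | intermediate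
17 | [(2E,4E)-5-[(1R,5R)-5-[(2E)-4-methoxy-3-methyl-4-oxobut-2-en-1-yl]-2,6,6-trimethylcyclohex-2-en-1-yl]-3-methylpenta-2,4-dien-1-yl]triphenylphosphonium bromide | COC(=O)/C(C)=C/C[C@H]1CC=C(C)[C@@H](/C=C/C(C)=C/C[P+](c2ccccc2)(c2ccccc2)c2ccccc2)C1(C)C.[Br-] | intermediate
18 | (R)-(−)-lavandulol [(2R)-5-methyl-2-(prop-1-en-2-yl)hex-4-en-1-ol] | OC[C@H](CC=C(C)C)C(C)=C | starting material
19 | (2S)-3-methyl-2-(3-methylbut-2-en-1-yl)butane-1,3-diol | OC[C@H](CC=C(C)C)C(C)(C)O | intermediate
20 | (2R)-3-hydroxy-3-methyl-2-(3-methylbut-2-en-1-yl)butanal | O=C[C@H](CC=C(C)C)C(C)(C)O | intermediate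
21 | (3E,5S)-6-hydroxy-6-methyl-5-(3-methylbut-2-en-1-yl)hept-3-en-2-one | CC(=O)/C=C/[C@H](CC=C(C)C)C(C)(C)O | intermediate
22 | (4E,6S)-3,7-dimethyl-6-(3-methylbut-2-en-1-yl)octa-1,4-diene-3,7-diol (C-3 epimers) | C=CC(C)(O)/C=C/[C@H](CC=C(C)C)C(C)(C)O | intermediate
23 | [(2E,4E,6S)-7-hydroxy-3,7-dimethyl-6-(3-methylbut-2-en-1-yl)octa-2,4-dien-1-yl]triphenylphosphonium bromide | c1ccc(cc1)[P+](c1ccccc1)(c1ccccc1)C/C=C(C)/C=C/[C@H](CC=C(C)C)C(C)(C)O.[Br-] | intermediate
24 | (2E)-4-acetoxy-2-methylbut-2-enal | CC(=O)OC/C=C(\C)C=O | starting material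
25 | phosphorus ylide of 23 (not isolated) | c1ccc(cc1)P(c1ccccc1)(c1ccccc1)=C/C=C(C)/C=C/[C@H](CC=C(C)C)C(C)(C)O | intermediate
26 | (2E,4E,6E,8E,10S)-11-hydroxy-3,7,11-trimethyl-10-(3-methylbut-2-en-1-yl)dodeca-2,4,6,8-tetraen-1-yl acetate | CC(=O)OC/C=C(C)/C=C/C=C(C)/C=C/[C@H](CC=C(C)C)C(C)(C)O | intermediate
27 | [(2E,4E,6E,8E,10S)-11-hydroxy-3,7,11-trimethyl-10-(3-methylbut-2-en-1-yl)dodeca-2,4,6,8-tetraen-1-yl]triphenylphosphonium bromide | c1ccc(cc1)[P+](c1ccccc1)(c1ccccc1)C/C=C(C)/C=C/C=C(C)/C=C/[C@H](CC=C(C)C)C(C)(C)O.[Br-] | intermediate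
28 | (2E,4E,6E)-2,7-dimethylocta-2,4,6-trienedial | O=C/C(C)=C/C=C/C=C(C)/C=O | starting material
29 | phosphorus ylide of 17 (not isolated) | COC(=O)/C(C)=C/C[C@H]1CC=C(C)[C@@H](/C=C/C(C)=C/C=P(c2ccccc2)(c2ccccc2)c2ccccc2)C1(C)C | intermediate
30 | methyl (2E)-2-methyl-4-[(1R,5R)-4,6,6-trimethyl-5-[(1E,3E,5E,7E,9E,11E)-3,7,12-trimethyl-13-oxotrideca-1,3,5,7,9,11-hexaen-1-yl]cyclohex-3-en-1-yl]but-2-enoate | COC(=O)/C(C)=C/C[C@H]1CC=C(C)[C@@H](/C=C/C(C)=C/C=C/C(C)=C/C=C/C=C(C)/C=O)C1(C)C | intermediate
31 | phosphorus ylide of 27 (not isolated) | c1ccc(cc1)P(c1ccccc1)(c1ccccc1)=C/C=C(C)/C=C/C=C(C)/C=C/[C@H](CC=C(C)C)C(C)(C)O | intermediate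
32 | C50 methyl ester: the target with CO2Me in place of the CH2OH of the C-2 side chain, (2R,6R,2′S), all-E | CC(C)=CC[C@@H](/C=C/C(C)=C/C=C/C(C)=C/C=C/C(C)=C/C=C/C=C(C)/C=C/C=C(C)/C=C/[C@@H]1C(C)=CC[C@H](C/C=C(\C)C(=O)OC)C1(C)C)C(C)(C)O | intermediate
33 | (2R,6R,2′S)-2-[(2E)-4-hydroxy-3-methylbut-2-en-1-yl]-2′-(3-methylbut-2-en-1-yl)-3′,4′-didehydro-1′,2′-dihydro-ε,ψ-caroten-1′-ol (all-E) | CC(C)=CC[C@@H](/C=C/C(C)=C/C=C/C(C)=C/C=C/C(C)=C/C=C/C=C(C)/C=C/C=C(C)/C=C/[C@@H]1C(C)=CC[C@H](C/C=C(\C)CO)C1(C)C)C(C)(C)O | target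

Total step count: 23. Longest linear sequence: 16 steps (steps 1 to 13, then 21 to 23); the acyclic branch (steps 14 to 20) joins at step 22.

Steps most likely to fail

Step 6. What may go wrong: the zerovalent nickel and the alkyne are consumed by oxidative cyclisation with the enoate, or alkyne oligomerisation outruns the slow entry of the hindered ketone into the nickelacycle. Fallback (sets out from 3, comes back at 9): the ring expansion is run before the enoate is built, so that the substrate has no second π-acceptor. Aldehyde 3 is masked with HC(OMe)3 and PPTS in MeOH as the keto acetal F1. Baeyer–Villiger oxidation (m-CPBA) gives the acetoxy acetal F2, methanolysis (K2CO3, MeOH) the cyclobutanol acetal F3, and Dess–Martin oxidation the cyclobutanone acetal F4. Insertion of 8 under the conditions of step 6 gives the silyl enone acetal F5. Aqueous acetic acid in THF frees the silyl enone aldehyde F6, and the stabilised ylide of step 2, which should react with the aldehyde and not with the hindered enone, gives 9.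

Step 8. What may go wrong: erosion of facial selectivity in the delivery of hydrogen to C-6, or slow and unselective addition of the borane to the hindered, conjugated exocyclic alkene. Fallback (sets out from 9, comes back at 12): the carbon is added as an enol ether and C-6 is set by C-protonation instead of hydroboration. Wittig reaction of 9 with Ph3P=CHOMe (from Ph3P(CH2OMe)Cl and KOt-Bu, THF) gives the methoxy dienyl ether F7. Hydrolysis with oxalic acid on wet silica should protonate the α-carbon (C-6) kinetically from the axial direction, anti to the pseudoaxial C-1 methyl group, and give the cis silyl aldehyde F8. NaBH4 in MeOH at 0 °C reduces F8 to 12.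

Step 11. What may go wrong: epimerisation at C-6 or migration of the ring double bond into conjugation while the hindered aldehyde 14 waits for a slow olefination. Fallback (sets out from 13, comes back at 17): the polarity is reversed so that no enolisable aldehyde is made, and steps 10 to 13 are bypassed. Mitsunobu reaction of 13 with 1-phenyl-1H-tetrazole-5-thiol (PPh3, DIAD, THF) gives the tetrazolyl sulfide F9, and oxidation with (NH4)6Mo7O24 and H2O2 in EtOH gives the tetrazolyl sulfone F10. Julia–Kocienski olefination of F10 with 24 (KN(SiMe3)2, DME, −60 °C) gives the dienyl acetate F11, and PPh3·HBr in MeOH converts F11 into 17 as in step 20.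

Further compounds
F1 | step 6 | keto acetal 1-[(1R,3R)-3-(2,2-dimethoxyethyl)-2,2-dimethylcyclobutyl]ethan-1-one | COC(OC)C[C@H]1C[C@@H](C(C)=O)C1(C)C
F2 | step 6 | acetoxy acetal (1R,3R)-3-(2,2-dimethoxyethyl)-2,2-dimethylcyclobutyl acetate | COC(OC)C[C@H]1C[C@@H](OC(C)=O)C1(C)C
F3 | step 6 | cyclobutanol acetal (1R,3R)-3-(2,2-dimethoxyethyl)-2,2-dimethylcyclobutan-1-ol | COC(OC)C[C@H]1C[C@@H](O)C1(C)C
F4 | step 6 | cyclobutanone acetal (3S)-3-(2,2-dimethoxyethyl)-2,2-dimethylcyclobutan-1-one | COC(OC)C[C@H]1CC(=O)C1(C)C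
F5 | step 6 | silyl enone acetal (5S)-5-(2,2-dimethoxyethyl)-2,6,6-trimethyl-3-(trimethylsilyl)cyclohex-2-en-1-one | COC(OC)C[C@H]1CC([Si](C)(C)C)=C(C)C(=O)C1(C)C
F6 | step 6 | silyl enone aldehyde 2-[(1S)-4,6,6-trimethyl-5-oxo-3-(trimethylsilyl)cyclohex-3-en-1-yl]acetaldehyde | O=CC[C@H]1CC([Si](C)(C)C)=C(C)C(=O)C1(C)C
F7 | step 8 | methoxy dienyl ether methyl (2E)-4-[(1S)-5-(methoxymethylidene)-4,6,6-trimethyl-3-(trimethylsilyl)cyclohex-3-en-1-yl]-2-methylbut-2-enoate | COC(=O)/C(C)=C/C[C@H]1CC([Si](C)(C)C)=C(C)C(=COC)C1(C)C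
F8 | step 8 | cis silyl aldehyde methyl (2E)-4-[(1S,5S)-5-formyl-4,6,6-trimethyl-3-(trimethylsilyl)cyclohex-3-en-1-yl]-2-methylbut-2-enoate | COC(=O)/C(C)=C/C[C@H]1CC([Si](C)(C)C)=C(C)[C@@H](C=O)C1(C)C
F9 | step 11 | tetrazolyl sulfide methyl (2E)-2-methyl-4-[(1R,5R)-4,6,6-trimethyl-5-{[(1-phenyl-1H-tetrazol-5-yl)sulfanyl]methyl}cyclohex-3-en-1-yl]but-2-enoate | COC(=O)/C(C)=C/C[C@H]1CC=C(C)[C@@H](CSc2nnnn2-c2ccccc2)C1(C)C
F10 | step 11 | tetrazolyl sulfone methyl (2E)-2-methyl-4-[(1R,5R)-4,6,6-trimethyl-5-{[(1-phenyl-1H-tetrazol-5-yl)sulfonyl]methyl}cyclohex-3-en-1-yl]but-2-enoate | COC(=O)/C(C)=C/C[C@H]1CC=C(C)[C@@H](CS(=O)(=O)c2nnnn2-c2ccccc2)C1(C)C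
F11 | step 11 | dienyl acetate methyl (2E)-4-[(1R,5R)-5-[(1E,3E)-5-(acetyloxy)-3-methylpenta-1,3-dien-1-yl]-4,6,6-trimethylcyclohex-3-en-1-yl]-2-methylbut-2-enoate | COC(=O)/C(C)=C/C[C@H]1CC=C(C)[C@@H](/C=C/C(C)=C/COC(C)=O)C1(C)C
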